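**Retrosynthetic overview**
- The strategy rests on ring C, the 2-hydroxy-4-methylphenyl ring: OH on C2 (ortho) and CH3 on C4 (para) to C1, which carries the side chain. This is the footprint of a 1,1-dioxygenated 3-methylbuta-1,3-diene added across a terminal ynone, so ring bonds C1–C2 and C5–C6 are cut.
- The Z enol ether allylic alcohol is traced back to a 2-aryl-2-(alkoxymethyl)oxirane (syn β-elimination), and that to the aryl alkoxymethyl ketone delivered by the benzannulation.
- The ynone comes from ethynylmagnesium bromide and a Weinreb amide ether, made by O-alkylation of the (S)-benzylic alcohol; the alcohol comes from asymmetric transfer hydrogenation of the 6-acetyl chromene.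
- Ring order: the benzopyran (rings A and B) is bought intact; ring C is built in step 6; an oxirane is closed in step 8 and opened in step 9.

Key step: step 6

Remark: the 1-(2,4-dialkoxyphenyl)ethyl C–O bond and the final enol ether are taken to be acid-labile, so no reaction or work-up after step 2 goes below about pH 3.

**Step 1**
Reactants: 1 7-methoxy-2,2-dimethyl-2H-chromene
Product: 2 1-(7-methoxy-2,2-dimethyl-2H-chromen-6-yl)ethan-1-one
Conditions: Ac2O, ZnCl2, CH2Cl2, 0 °C to rt
Reagents that add atoms: acetic anhydride, CC(=O)OC(C)=O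
Why: Friedel–Crafts acylation: C6 is para to the ring oxygen O1 and ortho to the 7-methoxy group and is the only unhindered doubly activated position (C8 lies between two oxygens), and the mild ZnCl2/Ac2O couple is chosen to spare the acid-sensitive C3=C4 bond.

**Step 2**
Reactants: 2 1-(7-methoxy-2,2-dimethyl-2H-chromen-6-yl)ethan-1-one
Product: 3 (S)-1-(7-methoxy-2,2-dimethyl-2H-chromen-6-yl)ethan-1-ol
Conditions: RuCl[(S,S)-TsDPEN](p-cymene) (1 mol %), HCO2Na, H2O/MeOH, 40 °C
Reagents that add atoms: none
Why: Noyori asymmetric transfer hydrogenation: the (S,S)-TsDPEN ruthenium hydride reduces aryl methyl ketones through the CH/π-stabilised six-membered transition state to the (S)-carbinols, formate makes the hydride transfer irreversible for this electron-rich ketone, the near-neutral aqueous medium avoids ionisation of the sensitive benzylic alcohol, and the chromene alkene is not reduced.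

**Step 3**
Reactants: 3 (S)-1-(7-methoxy-2,2-dimethyl-2H-chromen-6-yl)ethan-1-ol; 4 2-bromo-N-methoxy-N-methylacetamide
Product: 6 (S)-N-methoxy-2-[1-(7-methoxy-2,2-dimethyl-2H-chromen-6-yl)ethoxy]-N-methylacetamide, via sodium alkoxide 5 (not isolated)
Conditions: NaH, THF, 0 °C; then 4, Bu4NI (cat.), 0 °C to rt
Reagents that add atoms: none
Why: Williamson ether synthesis: the sodium alkoxide displaces bromide from the primary α-bromo amide in an SN2 reaction at the CH2Br carbon, so the benzylic C–O bond is never broken and the (S)-configuration is carried over unchanged.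

**Step 4**
Reactants: 6 (S)-N-methoxy-2-[1-(7-methoxy-2,2-dimethyl-2H-chromen-6-yl)ethoxy]-N-methylacetamide; 7 ethynylmagnesium bromide
Product: 9 (S)-1-[1-(7-methoxy-2,2-dimethyl-2H-chromen-6-yl)ethoxy]but-3-yn-2-one, via magnesium chelate 8 (not isolated)
Conditions: 7 (0.5 M in THF), THF, −20 to 0 °C; inverse quench into cold pH 3 citrate buffer/Et2O
Reagents that add atoms: none
Why: Weinreb ketone synthesis: the five-membered magnesium chelate 8 resists a second addition and collapses to the terminal ynone only in the cold, weakly acidic inverse quench, which also keeps the released N,O-dimethylhydroxylamine protonated so that it does not add to the ynone, while pH 3 is too mild to ionise the benzylic ether.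

**Step 5**
Reactants: 10 methyl 3-methylbut-2-enoate
Product: 12 1-methoxy-3-methyl-1-(trimethylsilyloxy)buta-1,3-diene, via lithium dienolate 11 (not isolated)
Conditions: LiN(iPr)2, THF, −78 °C; Me3SiCl, −78 °C to rt; distillation
Reagents that add atoms: chlorotrimethylsilane, C[Si](C)(C)Cl
Why: Kinetic γ-deprotonation of the β,β-dimethylacrylate gives the lithium dienolate 11, whose O-silylation by the hard electrophile Me3SiCl gives the vinylketene silyl acetal, a standard preparation of such dienes (E/Z isomerism at the acetal carbon is irrelevant because that carbon becomes aromatic).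

**Step 6**
Reactants: 9 (S)-1-[1-(7-methoxy-2,2-dimethyl-2H-chromen-6-yl)ethoxy]but-3-yn-2-one; 12 1-methoxy-3-methyl-1-(trimethylsilyloxy)buta-1,3-diene
Product: 15 (S)-1-(2-hydroxy-4-methylphenyl)-2-[1-(7-methoxy-2,2-dimethyl-2H-chromen-6-yl)ethoxy]ethan-1-one, via cycloadduct ketal 13 (not isolated), via aryl trimethylsilyl ether 14 (not isolated)
Conditions: 12 (2.5 equiv), PhMe, rt to 80 °C; then K2CO3 (cat.), THF/H2O, rt
Reagents that add atoms: none
Why: The electron-rich vinylketene silyl acetal 12 and the electron-poor alkyne of 9 undergo a normal-electron-demand, strongly asynchronous [4+2] cycloaddition in which the CH2 terminus of 12 attacks the unsubstituted alkyne carbon first and the dioxygenated terminus then bonds to the acyl-bearing carbon. Ring C is thereby closed in an intermolecular cycloaddition that makes both new ring bonds (C1–C2 and C5–C6 of the future arene) and gives the cyclohexa-1,4-diene ketal 13. Because the ketal carbon of 13 lies across the ring from a CH2 group, 13 aromatises without an oxidant by 1,4-loss of methanol to the silyl ether 14, which the mildly basic aqueous work-up hydrolyses to the hydrogen-bonded phenol 15. The closest known reaction type is the cycloaddition–aromatisation of 1-alkoxy-1-silyloxybutadienes with propiolates, acetylenedicarboxylates and alkynyl ketones to salicylate-type phenols. The one new stereocentre, the ketal carbon of 13, needs no control because it becomes an aromatic carbon, and the benzylic (S)-centre is not touched under the neutral thermal conditions. The step needs regioselectivity, secured by the matched polarisation (largest HOMO coefficient at the diene CH2, raised by both the 1,1-dioxy unit and the 3-methyl group, against the largest LUMO coefficient at the terminal ynone carbon), and chemoselectivity, secured because the ynone is the only electron-poor π bond and the electron-rich chromene C3=C4 bond is no dienophile for this diene.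

**Step 7**
Reactants: 15 (S)-1-(2-hydroxy-4-methylphenyl)-2-[1-(7-methoxy-2,2-dimethyl-2H-chromen-6-yl)ethoxy]ethan-1-one
Product: 16 (S)-1-[2-(tert-butyldimethylsilyloxy)-4-methylphenyl]-2-[1-(7-methoxy-2,2-dimethyl-2H-chromen-6-yl)ethoxy]ethan-1-one
Conditions: TBSCl, imidazole, DMAP (cat.), DMF, rt
Reagents that add atoms: tert-butyldimethylsilyl chloride, CC(C)(C)[Si](C)(C)Cl
Why: Standard silylation of a phenol (TBSCl–imidazole), needed because a free phenoxide would deactivate the ortho ketone toward the ylide in step 8, and the non-acidic conditions leave the benzylic ether and the ketone α-CH2 untouched.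

**Step 8**
Reactants: 16 (S)-1-[2-(tert-butyldimethylsilyloxy)-4-methylphenyl]-2-[1-(7-methoxy-2,2-dimethyl-2H-chromen-6-yl)ethoxy]ethan-1-one
Product: 18 2-[2-(tert-butyldimethylsilyloxy)-4-methylphenyl]-2-{[(S)-1-(7-methoxy-2,2-dimethyl-2H-chromen-6-yl)ethoxy]methyl}oxirane (both configurations at the oxirane carbon), via sulfonium betaine 17 (not isolated)
Conditions: Me3SI, n-BuLi, THF, −10 °C; then 16, −10 °C to rt; used crude
Reagents that add atoms: trimethylsulfonium iodide, C[S+](C)C.[I-]
Why: Corey–Chaykovsky epoxidation: the unstabilised sulfonium ylide adds to the ketone carbonyl and the betaine 17 closes by 3-exo-tet displacement of Me2S, the new oxirane carbon being formed as a mixture of two diastereomers that is of no consequence because this carbon becomes sp2 in step 9.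

**Step 9**
Reactants: 18 2-[2-(tert-butyldimethylsilyloxy)-4-methylphenyl]-2-{[(S)-1-(7-methoxy-2,2-dimethyl-2H-chromen-6-yl)ethoxy]methyl}oxirane
Product: 20 (Z)-2-[2-(tert-butyldimethylsilyloxy)-4-methylphenyl]-3-[(S)-1-(7-methoxy-2,2-dimethyl-2H-chromen-6-yl)ethoxy]prop-2-en-1-ol, via lithium alkoxide 19 (not isolated)
Conditions: LiN(iPr)2 (3 equiv), THF, −78 °C to rt; then H2O
Reagents that add atoms: none
Why: Lithium amide-promoted isomerisation of an epoxide to an allylic alcohol by syn β-elimination, known for alkoxymethyl oxiranes: the only β-hydrogens are those of the OCH2 group, and in the lithium-bridged cyclic transition state the alkoxy group turns away from the ortho-substituted aryl group toward the oxirane CH2, which places OR cis to CH2O and so gives the Z enol ether, while the benzylic stereocentre is not involved.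

**Step 10**
Reactants: 20 (Z)-2-[2-(tert-butyldimethylsilyloxy)-4-methylphenyl]-3-[(S)-1-(7-methoxy-2,2-dimethyl-2H-chromen-6-yl)ethoxy]prop-2-en-1-ol
Product: 21 (Z)-2-(2-hydroxy-4-methylphenyl)-3-[(S)-1-(7-methoxy-2,2-dimethyl-2H-chromen-6-yl)ethoxy]prop-2-en-1-ol (CNP0279099.1)
Conditions: Bu4NF, AcOH (1 equiv each), THF, 0 °C; chromatography on Et3N-deactivated silica
Reagents that add atoms: none
Why: Fluoride-mediated desilylation, buffered with one equivalent of AcOH, removes the silyl group (also if it has shifted to the primary oxygen in step 9) without acid, so the enol ether, the allylic alcohol and the benzylic (S)-ether survive and the target results.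

**Compound list**
1 | 7-methoxy-2,2-dimethyl-2H-chromene | COc1ccc2C=CC(C)(C)Oc2c1 | starting material
2 | 1-(7-methoxy-2,2-dimethyl-2H-chromen-6-yl)ethan-1-one | COc1cc2c(cc1C(C)=O)C=CC(C)(C)O2 | intermediate
3 | (S)-1-(7-methoxy-2,2-dimethyl-2H-chromen-6-yl)ethan-1-ol | COc1cc2c(cc1[C@H](C)O)C=CC(C)(C)O2 | intermediate
4 | 2-bromo-N-methoxy-N-methylacetamide | CON(C)C(=O)CBr | starting material
5 | sodium (S)-1-(7-methoxy-2,2-dimethyl-2H-chromen-6-yl)ethan-1-olate | COc1cc2c(cc1[C@H](C)[O-])C=CC(C)(C)O2.[Na+] | intermediate (not isolated)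
6 | (S)-N-methoxy-2-[1-(7-methoxy-2,2-dimethyl-2H-chromen-6-yl)ethoxy]-N-methylacetamide | COc1cc2c(cc1[C@H](C)OCC(=O)N(C)OC)C=CC(C)(C)O2 | intermediate
7 | ethynylmagnesium bromide | C#C[Mg]Br | starting material
8 | bromomagnesium alkoxide of the tetrahedral adduct of 6 and 7 (N-methoxy-N-methyl hemiaminal, chelated) | COc1cc2c(cc1[C@H](C)OCC(O[Mg]Br)(C#C)N(C)OC)C=CC(C)(C)O2 | intermediate (not isolated)
9 | (S)-1-[1-(7-methoxy-2,2-dimethyl-2H-chromen-6-yl)ethoxy]but-3-yn-2-one | COc1cc2c(cc1[C@H](C)OCC(=O)C#C)C=CC(C)(C)O2 | intermediate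
10 | methyl 3-methylbut-2-enoate | COC(=O)C=C(C)C | starting material
11 | lithium 1-methoxy-3-methylbuta-1,3-dien-1-olate | [Li+].[O-]C(OC)=CC(C)=C | intermediate (not isolated)
12 | 1-methoxy-3-methyl-1-(trimethylsilyloxy)buta-1,3-diene | COC(O[Si](C)(C)C)=CC(C)=C | intermediate
13 | 1-[6-methoxy-4-methyl-6-(trimethylsilyloxy)cyclohexa-1,4-dien-1-yl]-2-[(S)-1-(7-methoxy-2,2-dimethyl-2H-chromen-6-yl)ethoxy]ethan-1-one (both configurations at the ketal carbon) | COc1cc2c(cc1[C@H](C)OCC(=O)C1=CCC(C)=CC1(OC)O[Si](C)(C)C)C=CC(C)(C)O2 | intermediate (not isolated)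
14 | (S)-2-[1-(7-methoxy-2,2-dimethyl-2H-chromen-6-yl)ethoxy]-1-[4-methyl-2-(trimethylsilyloxy)phenyl]ethan-1-one | COc1cc2c(cc1[C@H](C)OCC(=O)c1ccc(C)cc1O[Si](C)(C)C)C=CC(C)(C)O2 | intermediate (not isolated)
15 | (S)-1-(2-hydroxy-4-methylphenyl)-2-[1-(7-methoxy-2,2-dimethyl-2H-chromen-6-yl)ethoxy]ethan-1-one | COc1cc2c(cc1[C@H](C)OCC(=O)c1ccc(C)cc1O)C=CC(C)(C)O2 | intermediate
16 | (S)-1-[2-(tert-butyldimethylsilyloxy)-4-methylphenyl]-2-[1-(7-methoxy-2,2-dimethyl-2H-chromen-6-yl)ethoxy]ethan-1-one | COc1cc2c(cc1[C@H](C)OCC(=O)c1ccc(C)cc1O[Si](C)(C)C(C)(C)C)C=CC(C)(C)O2 | intermediate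
17 | sulfonium betaine from 16 and dimethylsulfonium methylide | COc1cc2c(cc1[C@H](C)OCC([O-])(C[S+](C)C)c1ccc(C)cc1O[Si](C)(C)C(C)(C)C)C=CC(C)(C)O2 | intermediate (not isolated)
18 | 2-[2-(tert-butyldimethylsilyloxy)-4-methylphenyl]-2-{[(S)-1-(7-methoxy-2,2-dimethyl-2H-chromen-6-yl)ethoxy]methyl}oxirane (both configurations at the oxirane carbon) | COc1cc2c(cc1[C@H](C)OCC1(CO1)c1ccc(C)cc1O[Si](C)(C)C(C)(C)C)C=CC(C)(C)O2 | intermediate
19 | lithium alkoxide of 20 | COc1cc2c(cc1[C@H](C)O/C=C(\C[O-])c1ccc(C)cc1O[Si](C)(C)C(C)(C)C)C=CC(C)(C)O2.[Li+] | intermediate (not isolated)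
20 | (Z)-2-[2-(tert-butyldimethylsilyloxy)-4-methylphenyl]-3-[(S)-1-(7-methoxy-2,2-dimethyl-2H-chromen-6-yl)ethoxy]prop-2-en-1-ol | COc1cc2c(cc1[C@H](C)O/C=C(\CO)c1ccc(C)cc1O[Si](C)(C)C(C)(C)C)C=CC(C)(C)O2 | intermediate
21 | (Z)-2-(2-hydroxy-4-methylphenyl)-3-[(S)-1-(7-methoxy-2,2-dimethyl-2H-chromen-6-yl)ethoxy]prop-2-en-1-ol | COc1cc2c(cc1[C@H](C)O/C=C(\CO)c1ccc(C)cc1O)C=CC(C)(C)O2 | target

**Total step count:** 10
**Longest linear sequence:** 9 steps (steps 1–4 and 6–10; step 5 is the one-step diene branch)

**Steps most likely to fail**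

Step 6. After the first C–C bond the polarised intermediate may transfer silicon instead of closing the ring and leave open-chain Michael adducts. The ketene acetal double bond may also add [2+2], the ynone may oligomerise, or aromatisation may proceed by loss of silanol and give the methyl ether instead of the phenol. The fallback drops the benzannulation and introduces ring C as an aryl nucleophile. It sets out from Weinreb amide 6: 2-bromo-5-methylphenol F1 is treated with n-BuLi (2.1 equiv, Et2O/THF, −78 to 0 °C) to give lithium 2-lithio-5-methylphenolate F2 by O–H deprotonation and bromine–lithium exchange. Addition of 6 at −78 °C and a pH 5 quench (Weinreb ketone synthesis with an aryllithium) should give the phenol ketone 15, where the route is rejoined.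

Step 9. The amide may add to the oxirane CH2, metalate the oxirane CH2 or the benzylic C–H (Wittig-type rearrangement, erosion of the (S)-centre), or the elimination may show poor Z/E control. The fallback fixes the geometry at an enolate instead and sets out from silyl ketone 16, bypassing oxirane 18. KN(SiMe3)2 (THF, −78 °C) should give the chelated Z enolate, which PhNTf2 traps as (Z)-1-[2-(tert-butyldimethylsilyloxy)-4-methylphenyl]-2-[(S)-1-(7-methoxy-2,2-dimethyl-2H-chromen-6-yl)ethoxy]ethenyl trifluoromethanesulfonate F3, with OTf cis to the alkoxy group. Stille coupling with Bu3SnCH2OH (Pd(PPh3)4, LiCl, dioxane, 90 °C) replaces the triflate by CH2OH with retention of geometry and returns to the route at 20.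

Step 1. The Lewis acid may trigger cationic dimerisation or oligomerisation of the electron-rich C3=C4 bond, or acylation may occur at C3 instead of C6. The fallback sets out from 1 and uses the milder Vilsmeier–Haack formylation (POCl3, DMF, 0 to 60 °C; aq. NaOAc) to give 7-methoxy-2,2-dimethyl-2H-chromene-6-carbaldehyde F4. Addition of MeMgBr (THF, 0 °C) gives racemic 1-(7-methoxy-2,2-dimethyl-2H-chromen-6-yl)ethan-1-ol F5, and oxidation with MnO2 (CH2Cl2, rt) returns to the route at ketone 2.

**Further compounds**
F1 | step 6 | 2-bromo-5-methylphenol | Cc1ccc(Br)c(O)c1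
F2 | step 6 | lithium 2-lithio-5-methylphenolate | [Li]c1ccc(C)cc1O[Li]
F3 | step 9 | (Z)-1-[2-(tert-butyldimethylsilyloxy)-4-methylphenyl]-2-[(S)-1-(7-methoxy-2,2-dimethyl-2H-chromen-6-yl)ethoxy]ethenyl trifluoromethanesulfonate | COc1cc2c(cc1[C@H](C)O/C=C(\OS(=O)(=O)C(F)(F)F)c1ccc(C)cc1O[Si](C)(C)C(C)(C)C)C=CC(C)(C)O2
F4 | step 1 | 7-methoxy-2,2-dimethyl-2H-chromene-6-carbaldehyde | COc1cc2c(cc1C=O)C=CC(C)(C)O2
F5 | step 1 | racemic 1-(7-methoxy-2,2-dimethyl-2H-chromen-6-yl)ethan-1-ol | COc1cc2c(cc1C(C)O)C=CC(C)(C)O2
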